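**Retrosynthetic overview**
- The target diacetate comes from hydrodecarboxylation of a C12 carboxylic acid; its 7-ene comes from E1 opening of a C8–O δ-lactone, so the carboxyl is a traceless handle.
- The C2 acetate comes from C–H acetoxylation (C–O bond formation) of the saturated tricyclic lactone, in which the lactone and the C15 acetate switch off ring B and the side chain.
- The tricyclic lactone comes from one enantioselective polyene cascade of an acyclic trienoic acid: ring A first, ring B second, lactone ring C last (C8–O closure).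
- The trienoic acid comes from α-farnesylation of (R)-4-methyl-δ-valerolactone, itself made by asymmetric conjugate methylation of 5,6-dihydro-2H-pyran-2-one (sets C13).

Assumption: (2E,6E)-farnesyl bromide and 5,6-dihydro-2H-pyran-2-one are bought as catalogue reagents; labdane numbering is used for the polycycles and the extra carboxyl carbon on C12 is called C21.

**Route**

Step 1
Reactants: 1 5,6-dihydro-2H-pyran-2-one
Product: 3 (R)-4-methyltetrahydro-2H-pyran-2-one, via bromomagnesium enolate 2 (not isolated)
Conditions: MeMgBr (1.2 equiv), CuBr·SMe2 (5 mol %), (S)-1-[(Rp)-2-(diphenylphosphino)ferrocenyl]ethyldicyclohexylphosphine (6 mol %, antipode chosen to give 4R), t-BuOMe, −78 °C; 1 M HCl quench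
Reagents that add atoms: methylmagnesium bromide, C[Mg]Br
Why: Copper-catalysed asymmetric conjugate addition of a Grignard reagent to an α,β-unsaturated lactone, in which the chiral copper–diphosphine complex selects one enoate face and sets the future C13 centre (residual minor enantiomer is removed later, when all intermediates are diastereomers).

Step 2
Reactants: 3 (R)-4-methyltetrahydro-2H-pyran-2-one, 4 (2E,6E)-farnesyl bromide
Product: 6 (3S,4R)-4-methyl-3-[(2E,6E)-3,7,11-trimethyldodeca-2,6,10-trien-1-yl]tetrahydro-2H-pyran-2-one, via lithium enolate 5 (not isolated)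
Conditions: LiN(i-Pr)2 (1.1 equiv), THF, −78 °C; then 4 (0.9 equiv), DMPU, −78 → −30 °C
Reagents that add atoms: none
Why: Lactone enolate alkylation (SN2 on the allylic bromide, E,E geometry retained), the electrophile entering anti to the C4 methyl group to give the 3,4-trans lactone; this C12 centre only serves the next steps and is erased in step 7.

Step 3
Reactants: 6 (3S,4R)-4-methyl-3-[(2E,6E)-3,7,11-trimethyldodeca-2,6,10-trien-1-yl]tetrahydro-2H-pyran-2-one
Product: 8 (2S,3R)-5-acetoxy-3-methyl-2-[(2E,6E)-3,7,11-trimethyldodeca-2,6,10-trien-1-yl]pentanoic acid, via lithium hydroxy carboxylate 7 (not isolated)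
Conditions: LiOH·H2O (1.05 equiv), THF/H2O, 23 °C; evaporate; Ac2O (5 equiv), pyridine, DMAP (5 mol %), 0 → 23 °C; 1 M HCl work-up
Reagents that add atoms: lithium hydroxide, [Li+].[OH-]; acetic anhydride, CC(=O)OC(C)=O
Why: Lactone saponification followed by O-acetylation of the carboxylate salt (mixed anhydride hydrolysed on work-up), which blocks relactonisation, frees the carboxyl as cyclisation terminator and installs the C15 acetate of the target without touching a stereocentre.

Step 4
Reactants: 8 (2S,3R)-5-acetoxy-3-methyl-2-[(2E,6E)-3,7,11-trimethyldodeca-2,6,10-trien-1-yl]pentanoic acid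
Product: 9 (5R,8S,9S,10R,12S,13R)-15-acetoxy-8-hydroxy-ent-labdane-12-carboxylic acid δ-lactone (trans-fused rings A, B and C; lactone C8–O–C21(=O)–C12)
Conditions: (S)-2-hydroxy-2′-(2-fluorobenzyloxy)-1,1′-binaphthyl·SnCl4 (2 equiv), toluene, −78 °C, 72 h; chromatography, then crystallisation
Reagents that add atoms: none
Why: Enantioselective proton-initiated polyene cyclisation with a Lewis acid-assisted chiral Brønsted acid, in which face-selective protonation of the terminal alkene starts an all-chair anti cascade (ring A, then ring B) that fixes C5, C9 and C10 in the ent series and the carboxyl closes ring C by anti C8–O bond formation; material from the other decalin antipode is a diastereomer (C12 and C13 are already fixed) and is removed.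

Step 5
Reactants: 9 (5R,8S,9S,10R,12S,13R)-15-acetoxy-8-hydroxy-ent-labdane-12-carboxylic acid δ-lactone
Product: 10 (2R,5R,8S,9S,10R,12S,13R)-2,15-diacetoxy-8-hydroxy-ent-labdane-12-carboxylic acid δ-lactone (C2 acetate equatorial, trans to the C10 methyl)
Conditions: Mn(TMP)OAc (5 mol %, TMP = 5,10,15,20-tetramesitylporphyrinate), PhI(OAc)2 (2.0 equiv, slow addition), AcOH (5 equiv), Ac2O (1 equiv), PhCF3, 40 °C, Ar
Reagents that add atoms: (diacetoxyiodo)benzene, CC(=O)OI(OC(C)=O)c1ccccc1
Why: Proposed new method: manganese-porphyrin-catalysed C–H acetoxylation by acetate ligand transfer, in which PhI(OAc)2 turns the trivalent manganese acetate into an oxo pentavalent manganese species that abstracts hydrogen from C2 (the most electron-rich, least hindered methylene, since ring B is deactivated by the lactone oxygen and the side chain by the lactone carbonyl and the C15 acetate), and the C2 radical, escaping the slow hydroxyl rebound of manganese porphyrins in the water-free acetate medium, is trapped by a trans-diacetate tetravalent manganese porphyrin on the face opposite the syn-axial C10 and C4 methyl groups to give the equatorial (2R) acetate, which resists over-oxidation; the closest known reactions are the manganese-porphyrin C–H chlorination, fluorination and azidation of sclareolide at C2 (ligand transfer from tetravalent manganese) and manganese-catalysed γ-lactonisation by carboxylate rebound.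

Step 6
Reactants: 10 (2R,5R,8S,9S,10R,12S,13R)-2,15-diacetoxy-8-hydroxy-ent-labdane-12-carboxylic acid δ-lactone
Product: 12 (2R,5R,9R,10R,12S,13R)-2,15-diacetoxy-ent-labd-7-ene-12-carboxylic acid, via trimethylsilyl ester 11 (not isolated)
Conditions: TMSOTf (2.5 equiv), 2,6-lutidine (4 equiv), CH2Cl2, −40 → 0 °C; pH 4 aqueous work-up
Reagents that add atoms: none
Why: Silyl triflate-mediated E1 cleavage of a tertiary alkyl ester, in which O-silylation of the lactone carbonyl lets the C8–O bond ionise, the C8 cation loses the axial H7 as in the termination of polyene cyclisations to give the trisubstituted 7-ene, and the silyl ester cannot re-add, so the opening is irreversible and the C8 centre is erased.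

Step 7
Reactants: 12 (2R,5R,9R,10R,12S,13R)-2,15-diacetoxy-ent-labd-7-ene-12-carboxylic acid
Product: 13 (2R,5R,9R,10R,13S)-ent-labd-7-ene-2,15-diyl diacetate (CNP0220683.1)
Conditions: 9-mesitylacridine (10 mol %), 2,4,6-triisopropylbenzenethiol (10 mol %), CH2Cl2, 400 nm LED, 25 °C
Reagents that add atoms: none
Why: Photocatalytic hydrodecarboxylation (proton-coupled electron transfer in the acridine–acid complex, loss of CO2, hydrogen-atom transfer from the thiol to the secondary C12 radical), which removes the traceless carboxyl and with it the C12 centre while C13, the ring centres, the alkene and both acetates are untouched.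

**Compound list**

1 | 5,6-dihydro-2H-pyran-2-one | O=C1C=CCCO1 | starting material
2 | bromomagnesium (R)-4-methyl-5,6-dihydro-4H-pyran-2-olate | C[C@H]1C=C(O[Mg]Br)OCC1 | intermediate (not isolated)
3 | (R)-4-methyltetrahydro-2H-pyran-2-one | C[C@H]1CC(=O)OCC1 | intermediate
4 | (2E,6E)-farnesyl bromide | BrC/C=C(\C)CC/C=C(\C)CCC=C(C)C | starting material
5 | lithium (R)-4-methyl-5,6-dihydro-4H-pyran-2-olate | C[C@H]1C=C(O[Li])OCC1 | intermediate (not isolated)
6 | (3S,4R)-4-methyl-3-[(2E,6E)-3,7,11-trimethyldodeca-2,6,10-trien-1-yl]tetrahydro-2H-pyran-2-one | C[C@@H]1CCOC(=O)[C@H]1C/C=C(\C)CC/C=C(\C)CCC=C(C)C | intermediate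
7 | lithium (2S,3R)-5-hydroxy-3-methyl-2-[(2E,6E)-3,7,11-trimethyldodeca-2,6,10-trien-1-yl]pentanoate | OCC[C@@H](C)[C@H](C/C=C(\C)CC/C=C(\C)CCC=C(C)C)C(=O)[O-].[Li+] | intermediate (not isolated)
8 | (2S,3R)-5-acetoxy-3-methyl-2-[(2E,6E)-3,7,11-trimethyldodeca-2,6,10-trien-1-yl]pentanoic acid | CC(=O)OCC[C@@H](C)[C@H](C/C=C(\C)CC/C=C(\C)CCC=C(C)C)C(=O)O | intermediate
9 | (5R,8S,9S,10R,12S,13R)-15-acetoxy-8-hydroxy-ent-labdane-12-carboxylic acid δ-lactone | CC(=O)OCC[C@@H](C)[C@@H]1C[C@@H]2[C@](C)(CC[C@@H]3C(C)(C)CCC[C@@]23C)OC1=O | intermediate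
10 | (2R,5R,8S,9S,10R,12S,13R)-2,15-diacetoxy-8-hydroxy-ent-labdane-12-carboxylic acid δ-lactone | CC(=O)OCC[C@@H](C)[C@@H]1C[C@@H]2[C@](C)(CC[C@@H]3C(C)(C)C[C@@H](OC(C)=O)C[C@@]23C)OC1=O | intermediate
11 | trimethylsilyl (2R,5R,9R,10R,12S,13R)-2,15-diacetoxy-ent-labd-7-ene-12-carboxylate | CC(=O)OCC[C@@H](C)[C@@H](C(=O)O[Si](C)(C)C)C[C@@H]1C(C)=CC[C@@H]2C(C)(C)C[C@@H](OC(C)=O)C[C@@]12C | intermediate (not isolated)
12 | (2R,5R,9R,10R,12S,13R)-2,15-diacetoxy-ent-labd-7-ene-12-carboxylic acid | CC(=O)OCC[C@@H](C)[C@@H](C(=O)O)C[C@@H]1C(C)=CC[C@@H]2C(C)(C)C[C@@H](OC(C)=O)C[C@@]12C | intermediate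
13 | (2R,5R,9R,10R,13S)-ent-labd-7-ene-2,15-diyl diacetate | CC(=O)OCC[C@@H](C)CC[C@@H]1C(C)=CC[C@@H]2C(C)(C)C[C@@H](OC(C)=O)C[C@@]12C | target

**Step count and risks**

Total steps: 7. Longest linear sequence: 7 steps (1 to 13; farnesyl bromide 4 enters in step 2).

The three steps most likely to fail are the cyclisation (8 to 9), the new C–H acetoxylation (9 to 10) and the lactone opening (10 to 12).

The cyclisation of 8 may give low conversion or weak control with the chiral acid, because the substrate carries two stereocentres near the terminating carboxyl. The fallback replaces reagent control by separation. It sets out from 8, which is cyclised with an achiral superacid (ClSO3H, 2-nitropropane, −78 °C) to a roughly 1:1 mixture of 9 and the lactone of the natural decalin series F1. Because C12 and C13 are already fixed, these two are diastereomers (side chain on C12 axial in 9, equatorial in F1) and are separated by chromatography and crystallisation. The fallback comes back to the route at 9.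

The new acetoxylation of 9 may fail if acetate transfer from manganese is slower than oxygen rebound or radical decay, giving ketone, alkene or the C3 isomer. The fallback uses known chemistry and sets out from 9. Quinuclidine-mediated electrochemical methylene oxidation (quinuclidine, Me4NBF4, HFIP, MeCN, O2, carbon anode, constant current), established for C2 of sclareolide, gives the 2-ketone F2. NaBH4 in MeOH at 0 °C attacks from the equatorial side, since axial approach is blocked by the two syn-axial methyl groups, and gives the axial 2-alcohol F3. A Mitsunobu reaction with AcOH (PPh3, DIAD, toluene) inverts C2 and gives the equatorial acetate directly. The fallback comes back at 10.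

The opening of 10 may give the 8(17)- or 8-ene instead of the 7-ene, or may relactonise. The fallback removes the carboxyl before the elimination and sets out from 10. LiOH in THF/H2O followed by careful acidification gives the trihydroxy acid F4, used at once. Hydrodecarboxylation under the conditions of step 7 gives the triol F5. Ac2O in pyridine acetylates the primary and secondary hydroxyls only and gives the 8-hydroxy diacetate F6. E1 dehydration of the tertiary alcohol under the kinetic conditions that terminate superacid polyene cyclisations (FSO3H, 2-nitropropane, −78 °C, Et3N quench), now with no carboxyl to recapture the cation, gives the 7-ene. The fallback comes back at 13.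

**Further compounds**

F1 | step 4 | (5S,8R,9R,10S,12S,13R)-15-acetoxy-8-hydroxylabdane-12-carboxylic acid δ-lactone (natural decalin series) | CC(=O)OCC[C@@H](C)[C@@H]1C[C@H]2[C@@](C)(CC[C@H]3C(C)(C)CCC[C@]23C)OC1=O
F2 | step 5 | (5R,8S,9S,10R,12S,13R)-15-acetoxy-8-hydroxy-2-oxo-ent-labdane-12-carboxylic acid δ-lactone | CC(=O)OCC[C@@H](C)[C@@H]1C[C@@H]2[C@](C)(CC[C@@H]3C(C)(C)CC(=O)C[C@@]23C)OC1=O
F3 | step 5 | (2S,5R,8S,9S,10R,12S,13R)-15-acetoxy-2,8-dihydroxy-ent-labdane-12-carboxylic acid 8-lactone (axial 2-alcohol) | CC(=O)OCC[C@@H](C)[C@@H]1C[C@@H]2[C@](C)(CC[C@@H]3C(C)(C)C[C@H](O)C[C@@]23C)OC1=O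
F4 | step 6 | (2R,5R,8S,9S,10R,12S,13R)-2,8,15-trihydroxy-ent-labdane-12-carboxylic acid | OCC[C@@H](C)[C@@H](C(=O)O)C[C@@H]1[C@@](C)(O)CC[C@@H]2C(C)(C)C[C@@H](O)C[C@@]12C
F5 | step 6 | (2R,5R,8S,9S,10R,13S)-ent-labdane-2,8,15-triol | OCC[C@@H](C)CC[C@@H]1[C@@](C)(O)CC[C@@H]2C(C)(C)C[C@@H](O)C[C@@]12C
F6 | step 6 | (2R,5R,8S,9S,10R,13S)-8-hydroxy-ent-labdane-2,15-diyl diacetate | CC(=O)OCC[C@@H](C)CC[C@@H]1[C@@](C)(O)CC[C@@H]2C(C)(C)C[C@@H](OC(C)=O)C[C@@]12C
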